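## The problem

The target (33) is a resveratrol tetramer built as a chain of three heterocycles. A 2,3-diarylbenzofuran (benzo ring A) is joined through an E-stilbene double bond from its C4 to C5 of a 2,3-dihydrobenzofuran (DHB-1, benzo ring B). C3 of DHB-1 is bonded to C4 of a second dihydrobenzofuran (DHB-2, benzo ring C). Ring C therefore carries three contiguous substituents (C3 of DHB-1, C3 of DHB-2 and O1 of DHB-2) and is the most crowded part of the molecule.

There are four stereocentres: C2 and C3 of DHB-1 (2R,3R) and C2 and C3 of DHB-2 (2S,3S), both rings trans. In each ring C2 is a 4-oxybenzylic ether carbon that can ionise and reclose, so C2 can be corrected from C3 under thermodynamic control. The two C3 diarylmethine carbons cannot be corrected, lie in different rings and cannot be relied on to control each other, so two reagent-controlled events are needed.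

The fragile features are the nine phenols, the stilbene (acid, light) and the C2–O bonds. The cation from DHB-1 lies within reach of the 3,5-dioxygenated ring on C3 of DHB-2, and capture there would close a seven-membered ring.

The benzofuran has no stereocentre but a regiochemical problem: carbon at C4, oxygen at C6, and two different aryl groups at C2 and C3. O1, C7a, C3a, C3 with its aryl group and C4 with its carbon substituent map atom for atom onto O1, C8a, C4a, C4 and C5 of a coumarin whose ring A pattern is that of orsellinic acid. A bromine on C3 of that coumarin lets the lactone contract onto itself and leaves the lactone carbonyl as a C2 carboxyl group that can be exchanged for the 4-oxyphenyl ring.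

## Retrosynthesis

**33 ⇒ 32.** The nine O–H bonds are traced back to O–CH3 in 32. Methyl is preferred to benzyl, which would offer benzylic C–H bonds to the carbenes of steps 14 and 18 and would not survive AlCl3 in step 11. It is preferred to silyl, which would be lost in the alkali of step 9. The forward step must cleave nine ethers without opening either dihydrofuran or touching the stilbene.

**32 ⇒ 14 + 31.** The stilbene C=C is cut. Against an aryl–vinyl (Heck) cut it avoids 1,1-diarylethene regioisomers at the peri-hindered C4 of the benzofuran, and it divides the molecule into halves of similar size. Phosphorus is put on the benzofuran half (14) because its benzylic carbon is the orsellinate methyl and can be functionalised at the outset. The aldehyde is put on ring B (31), where it needs only an acetal. The forward reaction must give the E-alkene only, under base that leaves the C3–H bonds alone.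

**14 ⇒ 12 + 13.** The C2–aryl bond is cut to the acid 12 and 4-bromoanisole 13. The carboxyl group is exactly what the ring contraction leaves at C2, so it serves as the leaving group and no separate C2 activation is needed. C3 is already blocked, which is what a decarboxylative arylation of a benzofuran-2-carboxylic acid requires.

**12 ⇒ 10 (key).** The furan O1–C2 bond is opened and 12 is recognised as the contraction product of the 3-bromo-4-arylcoumarin 10. The coumarin C4 aryl becomes the C3 aryl, C5 becomes C4 and C7 becomes C6. Compared with closing the furan at C3–C3a by electrophilic cyclisation onto ring A, this cut asks nothing of ring A's directing effects: every ring A substituent is already placed. The forward reaction needs only the ring closure to outrun relactonisation.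

**10 ⇒ 8 + 9; 8 ⇒ 7 ⇒ 6.** The C4–aryl bond is cut to the triflate 8 and boronic acid 9. Bromine is introduced on the 4-hydroxycoumarin 6, where C3 is the single most nucleophilic carbon. Bromination after arylation would attack the dimethoxyphenyl ring first. The coupling must then distinguish C4–OTf from C3–Br, a selectivity known for the parent 3-bromo-4-triflyloxycoumarin.

**6 ⇒ 5 ⇒ 4 ⇒ 3 ⇒ 2 ⇒ 1.** The C3–C4 bond is cut (Claisen). The ester carbon of methyl orsellinate 1 becomes C4, an O-acetyl group supplies C2 and C3, and the ring methyl becomes the olefination carbon. A benzylic oxygen at that carbon was rejected for two reasons: ortho to the ester it lactonises to a phthalide, and as an alkoxide it would compete with the phenoxide in the key step. A phosphonate ester was rejected because hot alkali can hydrolyse it. A diphenylphosphine oxide (4 ⇒ 5) has neither liability and is itself the Horner–Wittig handle.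

**31 ⇒ 30.** Both C2 centres are inverted (trans ⇐ cis) and the aldehyde is masked as a dioxolane. This is imposed by the ring closure chosen for the dihydrofurans, which is cis-selective. The forward step uses acid to let both C2–O bonds ionise and reclose to the more stable trans rings and to hydrolyse the acetal.

**30 ⇒ 28.** The C2–C3 bond of DHB-1 is cut, via diazo compound 29. A C2–O cut by cation capture would leave C3 without absolute control. Insertion of a diaryl carbene into the ArO–CH2–Ar C–H bond under a chiral dirhodium carboxylate, Rh2(PTAD)4 (dirhodium tetrakis[(1-adamantyl)(phthalimido)acetate]), sets C3 by reagent control. The 4-methoxybenzyl ether is not a protecting group: it becomes C2 and its aryl group.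

**28 ⇒ 22 + 25.** The bond between C4 of ring C and the future C3 of DHB-1 is cut to the aryl bromide 22 and the nitrile 25. An aryllithium adds once to a nitrile and gives the imine oxidation level directly, so the hydrazone follows by transimination. This avoids a carbinol, an oxidation and a hindered ketone condensation.

**22 ⇒ 20 ⇒ 19 ⇒ 17 ⇒ 15 + 16 (and 18).** The same C2–C3 cut is applied to DHB-2 on a simple substrate. Bromine is the placeholder for the later lithiation. Ketone 17 comes in one Friedel–Crafts operation from 15 and 16, and AlCl3 cleaves only the methoxy group ortho to the new carbonyl, which singles out the oxygen that becomes O1. Alkylation with 18 gives 19.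

**25 ⇒ 24 ⇒ 23 + 18.** Ring B is bought as 5-formyl-2-hydroxybenzonitrile 23. O-alkylation with 18 and acetalisation are the only operations.

## Roads not taken

**Alternative 1:** The cut is the C5–C6 bond of ring A; the whole benzo ring is built onto a finished 2,3-diarylfuran. In the forward step the diazoketone A2 undergoes Wolff rearrangement (light or PhCO2Ag) to a furyl ketene. The ketene, the furan C2=C3 bond and the acrylate C=CH2 then close by 6π electrocyclisation, and tautomerisation gives the phenol ester A1.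
- Merits: the regiochemistry of ring A is fixed by construction, the conditions are neutral, and the C6 oxygen arrives free and differentiated. It also avoids the triflate/bromide selectivity and the strongly basic steps of the chosen plan.
- Weak points: A2 is a furan with four different substituents, and its assembly is likely to be longer than the whole coumarin sequence. Diazomethane chemistry is needed. A1 still requires O-methylation and three steps from ester to olefination handle.
- Comparison: the key step is as plausible as the ring contraction. The chosen plan buys ring A with its substituents in place (1) and carries the olefination handle from step 4.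

**Alternative 2:** The cut is the C2–C3 bond of DHB-1, made on a substrate that already holds a trans DHB-2. In the forward step the diaryldiazomethane A4 is decomposed by the appropriate Rh2(PTAD)4 enantiomer. The carbene inserts into the benzylic C–H bond of the ortho 4-methoxybenzyl ether to give bromide A3, with DHB-1 cis and C3 as required.
- Merits: this is the one catalytic ring closure that sets C3 of a 2,3-diaryl-dihydrobenzofuran by reagent control. The bromide keeps a Heck union open as well as an olefination.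
- Weak points: as an organising idea it leaves ring A and the benzofuran unsolved. From A3 a benzylic phosphorus reagent is four steps away. The insertion is run late on a hindered chiral substrate, and C2 must still be inverted.
- Comparison: this road is not taken as the centre of the plan, but its ring closure is borrowed twice (steps 14 and 18), so on the eastern half it is as good by definition and more flexible in its handle. The chosen plan adds a high-confidence key step for the benzofuran and an acetal in place of bromine, so that the aldehyde appears in the same operation as the inversion at C2.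

**Alternative 3:** The cut is C3–C3a of the benzofuran. In the forward step the α-aryloxy ketone A6 is treated with Bi(OTf)3 or BCl3. The aryloxy ring attacks the ketone carbon at the position para to its methoxy group, and loss of water gives ester A5 with both aryl groups already in place.
- Merits: it is the shortest access to the fully substituted benzofuran (ether formation, then one step), and no C2 arylation is needed.
- Weak points: regiochemistry rests on a para-methoxy preference at a position flanked by the ester; the other ortho position, between the two oxygens, competes. The ring is deactivated by the ester. A5 needs three further steps (reduction, bromination, Arbuzov) to reach 14.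
- Comparison: even with those steps this road should reach 14 in about three steps fewer than the chosen plan, and that advantage is real. The chosen plan offers regiochemistry that is never in question, no isomer separation, no strong Lewis acid on the benzofuran half, and a handle that needs no redox adjustment.

Key step: step 9

Assumption: in each insertion, whichever enantiomer of Rh2(PTAD)4 gives the required C3 centre (3S in step 14, 3R in step 18) is meant.

## Route

Step 1
Reactants: 1 methyl orsellinate (methyl 2,4-dihydroxy-6-methylbenzoate)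
Product: 2 methyl 2-hydroxy-4-methoxy-6-methylbenzoate
Conditions: MeI (1.1 equiv), K2CO3, acetone, rt to 40 °C
Reagents that add atoms: iodomethane, CI
Why: Williamson O-methylation; the 2-OH is hydrogen-bonded to the ester carbonyl and is the less nucleophilic, so one equivalent of MeI should take the 4-OH.

Step 2
Reactants: 2 methyl 2-hydroxy-4-methoxy-6-methylbenzoate
Product: 3 methyl 2-acetoxy-4-methoxy-6-methylbenzoate
Conditions: Ac2O, pyridine, DMAP (cat.), CH2Cl2, rt
Reagents that add atoms: acetic anhydride, CC(=O)OC(C)=O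
Why: DMAP-catalysed O-acetylation; the acetate supplies C2 and C3 of the coumarin and makes the ring less prone to electrophilic bromination in step 3.

Step 3
Reactants: 3 methyl 2-acetoxy-4-methoxy-6-methylbenzoate
Product: 4 methyl 2-acetoxy-6-(bromomethyl)-4-methoxybenzoate
Conditions: NBS (1.05 equiv), AIBN (cat.), PhCF3, 85 °C
Reagents that add atoms: N-bromosuccinimide, O=C1CCC(=O)N1Br
Why: Wohl–Ziegler bromination; with the phenol acylated and a non-polar medium, the radical chain at the only benzylic C–H position should outpace ring bromination.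

Step 4
Reactants: 4 methyl 2-acetoxy-6-(bromomethyl)-4-methoxybenzoate
Product: 5 methyl 2-acetoxy-6-[(diphenylphosphoryl)methyl]-4-methoxybenzoate
Conditions: Ph2POEt (1.1 equiv), toluene, 100 °C
Reagents that add atoms: ethyl diphenylphosphinite, CCOP(c1ccccc1)c1ccccc1
Why: Michaelis–Arbuzov reaction of a benzylic bromide with a phosphinite; the phosphine oxide has no hydrolysable P–O ester bond, so it should pass the alkali of step 9 and serve directly as the Horner–Wittig handle in step 20.

Step 5
Reactants: 5 methyl 2-acetoxy-6-[(diphenylphosphoryl)methyl]-4-methoxybenzoate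
Product: 6 5-[(diphenylphosphoryl)methyl]-4-hydroxy-7-methoxy-2H-chromen-2-one
Conditions: LiN(SiMe3)2 (3.2 equiv), THF, −78 to 0 °C; then 1 M HCl
Reagents that add atoms: none
Why: Intramolecular Claisen (Dieckmann-type) condensation of the aryl acetate enolate onto the ortho methyl ester closes the six-membered lactone; excess base allows for the acidic CH2P(O)Ph2 group, and the product leaves the equilibrium as its stabilised 4-oxido anion.

Step 6
Reactants: 6 5-[(diphenylphosphoryl)methyl]-4-hydroxy-7-methoxy-2H-chromen-2-one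
Product: 7 3-bromo-5-[(diphenylphosphoryl)methyl]-4-hydroxy-7-methoxy-2H-chromen-2-one
Conditions: NBS (1.0 equiv), CH2Cl2, 0 °C
Reagents that add atoms: N-bromosuccinimide, O=C1CCC(=O)N1Br
Why: Electrophilic bromination at the enol carbon of a vinylogous acid; C3 is by far the most nucleophilic carbon, and the step is placed before the dimethoxyphenyl ring is present because that ring would otherwise be brominated first.

Step 7
Reactants: 7 3-bromo-5-[(diphenylphosphoryl)methyl]-4-hydroxy-7-methoxy-2H-chromen-2-one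
Product: 8 3-bromo-5-[(diphenylphosphoryl)methyl]-7-methoxy-2-oxo-2H-chromen-4-yl trifluoromethanesulfonate
Conditions: PhNTf2 (1.2 equiv), Et3N, DMAP (cat.), CH2Cl2, 0 °C to rt
Reagents that add atoms: N-phenylbis(trifluoromethanesulfonimide), O=S(=O)(N(c1ccccc1)S(=O)(=O)C(F)(F)F)C(F)(F)F
Why: O-sulfonylation of the 4-oxidocoumarin; the triflimide is used instead of Tf2O because the anhydride would also activate the phosphoryl oxygen.

Step 8
Reactants: 8 3-bromo-5-[(diphenylphosphoryl)methyl]-7-methoxy-2-oxo-2H-chromen-4-yl trifluoromethanesulfonate; 9 (3,5-dimethoxyphenyl)boronic acid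
Product: 10 3-bromo-4-(3,5-dimethoxyphenyl)-5-[(diphenylphosphoryl)methyl]-7-methoxy-2H-chromen-2-one
Conditions: Pd(PPh3)4 (5 mol%), K3PO4, THF, 60 °C
Reagents that add atoms: none
Why: Suzuki–Miyaura coupling; oxidative addition of zerovalent palladium is fastest at the C4–OTf bond (β-carbon of the unsaturated lactone), as is known for 3-bromo-4-triflyloxycoumarins, so C3–Br should be kept; one equivalent of 9 and a mild temperature guard against double coupling.

Step 9
Reactants: 10 3-bromo-4-(3,5-dimethoxyphenyl)-5-[(diphenylphosphoryl)methyl]-7-methoxy-2H-chromen-2-one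
Product: 12 3-(3,5-dimethoxyphenyl)-4-[(diphenylphosphoryl)methyl]-6-methoxy-1-benzofuran-2-carboxylic acid, via ring-opened bromoacrylate dianion 11 (not isolated)
Conditions: NaOH (2 M aq., 6 equiv), EtOH, 80 °C; then 2 M HCl to pH 2
Reagents that add atoms: sodium hydroxide, [Na+].[OH-]
Why: Hydroxide adds to the lactone carbonyl of 10 and opens it to the dianion 11, an (E)-2-bromoacrylate in which the carboxylate is cis and the bromine trans to ring A. The ring A phenoxide then attacks the bromine-bearing carbon (the old C3), bromide leaves, and the O1–C2 bond of the furan is formed with the former lactone carbonyl as the exocyclic C2 carboxylate; this is the Perkin coumarin-to-benzofuran rearrangement, known for 3-halocoumarins including 4-substituted ones. The closure forms a five-membered ring and is formally 5-endo-trig when drawn as addition–elimination. It is feasible either as an in-plane attack on the C–Br σ* orbital, for which lactone opening delivers the right geometry, or through a β-carbanion that is doubly benzylic here. No stereocentre is formed. The selectivity needed is contraction over mere saponification followed by relactonisation on acidification; heating until the slower cyclisation is complete, the irreversible loss of bromide and the aromaticity of the furan secure it. Relief of the peri strain between the C4 aryl group and the C5 substituent on going from the six- to the five-membered ring should help. The substrate offers no second nucleophile, because the benzylic carbon carries phosphorus and not oxygen, and the aryl methyl ethers and the phosphine oxide are inert to alkali. The carboxyl group formed is the leaving group of step 10.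

Step 10
Reactants: 12 3-(3,5-dimethoxyphenyl)-4-[(diphenylphosphoryl)methyl]-6-methoxy-1-benzofuran-2-carboxylic acid; 13 4-bromoanisole
Product: 14 {[3-(3,5-dimethoxyphenyl)-6-methoxy-2-(4-methoxyphenyl)-1-benzofuran-4-yl]methyl}(diphenyl)phosphine oxide
Conditions: Pd[P(t-Bu)3]2 (5 mol%), n-Bu4NCl, Cs2CO3, DMF, 170 °C (microwave)
Reagents that add atoms: none
Why: Palladium-catalysed decarboxylative cross-coupling of a heteroaryl-2-carboxylic acid with an aryl bromide (ipso palladation at C2 with loss of CO2, then reductive elimination); C3 is blocked by the aryl group, the pattern for which this coupling is cleanest, and Cs2CO3 is too weak to ionise the CH2P(O)Ph2 group.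

Step 11
Reactants: 15 1-bromo-3,5-dimethoxybenzene; 16 3,5-dimethoxybenzoyl chloride
Product: 17 (2-bromo-6-hydroxy-4-methoxyphenyl)(3,5-dimethoxyphenyl)methanone
Conditions: AlCl3 (3 equiv), ClCH2CH2Cl, 0 to 60 °C; aq. HCl work-up
Reagents that add atoms: none
Why: Friedel–Crafts aroylation at the position ortho to bromine and para to a methoxy group (the site taken by formylation and acylation of 5-substituted 1,3-dimethoxybenzenes), followed in the same pot by chelation-directed cleavage of the one methoxy group ortho to the new carbonyl.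

Step 12
Reactants: 17 (2-bromo-6-hydroxy-4-methoxyphenyl)(3,5-dimethoxyphenyl)methanone; 18 4-methoxybenzyl chloride
Product: 19 {2-bromo-4-methoxy-6-[(4-methoxybenzyl)oxy]phenyl}(3,5-dimethoxyphenyl)methanone
Conditions: K2CO3, n-Bu4NI (cat.), DMF, 60 °C
Reagents that add atoms: none
Why: Williamson etherification of the chelated phenol; the benzyl group is skeleton, since its CH2 becomes C2 and its ring the 2-aryl group of DHB-2.

Step 13
Reactants: 19 {2-bromo-4-methoxy-6-[(4-methoxybenzyl)oxy]phenyl}(3,5-dimethoxyphenyl)methanone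
Product: 20 [{2-bromo-4-methoxy-6-[(4-methoxybenzyl)oxy]phenyl}(3,5-dimethoxyphenyl)methylidene]hydrazine (E/Z mixture)
Conditions: N2H4·H2O (excess), AcOH (cat.), EtOH, 90 °C (sealed tube)
Reagents that add atoms: hydrazine, NN
Why: Hydrazone formation from a diaryl ketone; the carbonyl is flanked by Br and OCH2Ar, so excess hydrazine and heat are used, and without copper the aryl bromide should not be displaced.

Step 14
Reactants: 20 [{2-bromo-4-methoxy-6-[(4-methoxybenzyl)oxy]phenyl}(3,5-dimethoxyphenyl)methylidene]hydrazine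
Product: 22 (2R,3S)-4-bromo-3-(3,5-dimethoxyphenyl)-6-methoxy-2-(4-methoxyphenyl)-2,3-dihydro-1-benzofuran (cis), via diaryldiazomethane 21 (not isolated)
Conditions: MnO2, CH2Cl2, 0 °C; filter; then Rh2(PTAD)4 (1 mol%, enantiomer chosen for 3S), CH2Cl2, 0 °C to rt
Reagents that add atoms: none
Why: Oxidation of the hydrazone to the diazo compound, then intramolecular C–H insertion of the donor/donor rhodium carbene into the ArO–CH2–Ar bond closes the five-membered ring at C2–C3; the chiral carboxylate ligands choose the carbene face and so set C3 (S), and the concerted insertion places the two aryl groups cis, which sets C2 (R).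

Step 15
Reactants: 23 5-formyl-2-hydroxybenzonitrile; 18 4-methoxybenzyl chloride
Product: 24 5-formyl-2-[(4-methoxybenzyl)oxy]benzonitrile
Conditions: K2CO3, DMF, 50 °C
Reagents that add atoms: none
Why: Williamson etherification of an acidic phenol; as in step 12 the benzyl group is skeleton (C2 and the 2-aryl group of DHB-1).

Step 16
Reactants: 24 5-formyl-2-[(4-methoxybenzyl)oxy]benzonitrile
Product: 25 5-(1,3-dioxolan-2-yl)-2-[(4-methoxybenzyl)oxy]benzonitrile
Conditions: HOCH2CH2OH, PPTS (cat.), toluene, reflux (Dean–Stark)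
Reagents that add atoms: ethane-1,2-diol, OCCO
Why: Acetalisation masks the aldehyde against the aryllithium and hydrazine of step 17; the acetal of a 4-alkoxybenzaldehyde is released by the acid of step 19, and PPTS is too weak to cleave the aryl benzyl ether.

Step 17
Reactants: 22 (2R,3S)-4-bromo-3-(3,5-dimethoxyphenyl)-6-methoxy-2-(4-methoxyphenyl)-2,3-dihydro-1-benzofuran; 25 5-(1,3-dioxolan-2-yl)-2-[(4-methoxybenzyl)oxy]benzonitrile
Product: 28 [{(2R,3S)-3-(3,5-dimethoxyphenyl)-6-methoxy-2-(4-methoxyphenyl)-2,3-dihydro-1-benzofuran-4-yl}{5-(1,3-dioxolan-2-yl)-2-[(4-methoxybenzyl)oxy]phenyl}methylidene]hydrazine (E/Z mixture), via aryllithium 26 (not isolated), via N-H ketimine 27 (not isolated)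
Conditions: t-BuLi (2.0 equiv), THF, −78 °C; then 25, −78 to 0 °C; MeOH; then N2H4·H2O, AcOH (cat.), EtOH, 70 °C
Reagents that add atoms: hydrazine, NN
Why: Bromine–lithium exchange, single addition of the aryllithium to the nitrile (the N-lithio ketimine cannot add again), protonation and transimination with hydrazine give the hydrazone without a ketone or an oxidation step; the stereocentres are not involved and should survive at −78 °C.

Step 18
Reactants: 28 [{(2R,3S)-3-(3,5-dimethoxyphenyl)-6-methoxy-2-(4-methoxyphenyl)-2,3-dihydro-1-benzofuran-4-yl}{5-(1,3-dioxolan-2-yl)-2-[(4-methoxybenzyl)oxy]phenyl}methylidene]hydrazine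
Product: 30 (2S,3R)-3-[(2R,3S)-3-(3,5-dimethoxyphenyl)-6-methoxy-2-(4-methoxyphenyl)-2,3-dihydro-1-benzofuran-4-yl]-5-(1,3-dioxolan-2-yl)-2-(4-methoxyphenyl)-2,3-dihydro-1-benzofuran (both rings cis), via diaryldiazomethane 29 (not isolated)
Conditions: MnO2, CH2Cl2, 0 °C; filter; then Rh2(PTAD)4 (2 mol%, enantiomer chosen for 3R in DHB-1), CH2Cl2, 0 °C to rt
Reagents that add atoms: none
Why: The same oxidation and donor/donor carbene C–H insertion as in step 14 closes DHB-1 at C2–C3; Rh2(PTAD)4 is meant to set C3 (R) by reagent control over the bias of the existing ring, and the concerted insertion sets C2 (S) cis to it.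

Step 19
Reactants: 30 (2S,3R)-3-[(2R,3S)-3-(3,5-dimethoxyphenyl)-6-methoxy-2-(4-methoxyphenyl)-2,3-dihydro-1-benzofuran-4-yl]-5-(1,3-dioxolan-2-yl)-2-(4-methoxyphenyl)-2,3-dihydro-1-benzofuran
Product: 31 (2R,3R)-3-[(2S,3S)-3-(3,5-dimethoxyphenyl)-6-methoxy-2-(4-methoxyphenyl)-2,3-dihydro-1-benzofuran-4-yl]-2-(4-methoxyphenyl)-2,3-dihydro-1-benzofuran-5-carbaldehyde (both rings trans)
Conditions: CF3CO2H, CH2Cl2, 0 °C to rt; then H2O
Reagents that add atoms: water, O
Why: Acid-promoted reversible heterolysis of each C2–O bond to a 4-methoxybenzylic cation and reclosure under thermodynamic control inverts C2 in both rings to the more stable trans arrangement while C3 is untouched (a known cis-to-trans epimerisation of 2-aryl-dihydrobenzofurans); water then hydrolyses the acetal.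

Step 20
Reactants: 14 {[3-(3,5-dimethoxyphenyl)-6-methoxy-2-(4-methoxyphenyl)-1-benzofuran-4-yl]methyl}(diphenyl)phosphine oxide; 31 (2R,3R)-3-[(2S,3S)-3-(3,5-dimethoxyphenyl)-6-methoxy-2-(4-methoxyphenyl)-2,3-dihydro-1-benzofuran-4-yl]-2-(4-methoxyphenyl)-2,3-dihydro-1-benzofuran-5-carbaldehyde
Product: 32 (2R,3R)-3-[(2S,3S)-3-(3,5-dimethoxyphenyl)-6-methoxy-2-(4-methoxyphenyl)-2,3-dihydro-1-benzofuran-4-yl]-5-{(E)-2-[3-(3,5-dimethoxyphenyl)-6-methoxy-2-(4-methoxyphenyl)-1-benzofuran-4-yl]ethenyl}-2-(4-methoxyphenyl)-2,3-dihydro-1-benzofuran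
Conditions: KOt-Bu (1.5 equiv), THF, 0 °C to rt
Reagents that add atoms: none
Why: Horner–Wittig olefination; the stabilised benzylic phosphine oxide anion adds reversibly to the non-enolisable aldehyde, and syn-elimination of diphenylphosphinate from the favoured adduct should give the E-stilbene, without affecting the four stereocentres.

Step 21
Reactants: 32 (2R,3R)-3-[(2S,3S)-3-(3,5-dimethoxyphenyl)-6-methoxy-2-(4-methoxyphenyl)-2,3-dihydro-1-benzofuran-4-yl]-5-{(E)-2-[3-(3,5-dimethoxyphenyl)-6-methoxy-2-(4-methoxyphenyl)-1-benzofuran-4-yl]ethenyl}-2-(4-methoxyphenyl)-2,3-dihydro-1-benzofuran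
Product: 33 5-[(2S,3S)-4-[(2R,3R)-5-{(E)-2-[3-(3,5-dihydroxyphenyl)-6-hydroxy-2-(4-hydroxyphenyl)-1-benzofuran-4-yl]ethenyl}-2-(4-hydroxyphenyl)-2,3-dihydro-1-benzofuran-3-yl]-6-hydroxy-2-(4-hydroxyphenyl)-2,3-dihydro-1-benzofuran-3-yl]benzene-1,3-diol (CNP0135983.1)
Conditions: BBr3 (excess), CH2Cl2, −78 °C to rt; then MeOH, H2O
Reagents that add atoms: none
Why: Lewis-acid cleavage of the nine aryl methyl ethers, the usual last step for permethylated resveratrol oligomers with stilbene, benzofuran and trans-dihydrobenzofuran units; both dihydrofurans are already the thermodynamic trans isomers, so any C2–O ionisation and reclosure should return the same configuration.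

## Compound list

1 | methyl orsellinate (methyl 2,4-dihydroxy-6-methylbenzoate) | COC(=O)c1c(C)cc(O)cc1O | starting material
2 | methyl 2-hydroxy-4-methoxy-6-methylbenzoate | COC(=O)c1c(C)cc(OC)cc1O | intermediate
3 | methyl 2-acetoxy-4-methoxy-6-methylbenzoate | COC(=O)c1c(C)cc(OC)cc1OC(C)=O | intermediate
4 | methyl 2-acetoxy-6-(bromomethyl)-4-methoxybenzoate | COC(=O)c1c(CBr)cc(OC)cc1OC(C)=O | intermediate
5 | methyl 2-acetoxy-6-[(diphenylphosphoryl)methyl]-4-methoxybenzoate | COC(=O)c1c(CP(=O)(c2ccccc2)c2ccccc2)cc(OC)cc1OC(C)=O | intermediate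
6 | 5-[(diphenylphosphoryl)methyl]-4-hydroxy-7-methoxy-2H-chromen-2-one | O=c1cc(O)c2c(CP(=O)(c3ccccc3)c3ccccc3)cc(OC)cc2o1 | intermediate
7 | 3-bromo-5-[(diphenylphosphoryl)methyl]-4-hydroxy-7-methoxy-2H-chromen-2-one | O=c1c(Br)c(O)c2c(CP(=O)(c3ccccc3)c3ccccc3)cc(OC)cc2o1 | intermediate
8 | 3-bromo-5-[(diphenylphosphoryl)methyl]-7-methoxy-2-oxo-2H-chromen-4-yl trifluoromethanesulfonate | O=c1c(Br)c(OS(=O)(=O)C(F)(F)F)c2c(CP(=O)(c3ccccc3)c3ccccc3)cc(OC)cc2o1 | intermediate
9 | (3,5-dimethoxyphenyl)boronic acid | COc1cc(B(O)O)cc(OC)c1 | starting material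
10 | 3-bromo-4-(3,5-dimethoxyphenyl)-5-[(diphenylphosphoryl)methyl]-7-methoxy-2H-chromen-2-one | O=c1c(Br)c(-c2cc(OC)cc(OC)c2)c2c(CP(=O)(c3ccccc3)c3ccccc3)cc(OC)cc2o1 | intermediate
11 | (E)-2-bromo-3-(3,5-dimethoxyphenyl)-3-{2-[(diphenylphosphoryl)methyl]-6-hydroxy-4-methoxyphenyl}prop-2-enoic acid, present in the flask as its disodium salt | OC(=O)/C(Br)=C(/c1cc(OC)cc(OC)c1)c1c(O)cc(OC)cc1CP(=O)(c1ccccc1)c1ccccc1 | intermediate
12 | 3-(3,5-dimethoxyphenyl)-4-[(diphenylphosphoryl)methyl]-6-methoxy-1-benzofuran-2-carboxylic acid | OC(=O)c1oc2cc(OC)cc(CP(=O)(c3ccccc3)c3ccccc3)c2c1-c1cc(OC)cc(OC)c1 | intermediate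
13 | 4-bromoanisole | COc1ccc(Br)cc1 | starting material
14 | {[3-(3,5-dimethoxyphenyl)-6-methoxy-2-(4-methoxyphenyl)-1-benzofuran-4-yl]methyl}(diphenyl)phosphine oxide | COc1ccc(-c2oc3cc(OC)cc(CP(=O)(c4ccccc4)c4ccccc4)c3c2-c2cc(OC)cc(OC)c2)cc1 | intermediate
15 | 1-bromo-3,5-dimethoxybenzene | COc1cc(Br)cc(OC)c1 | starting material
16 | 3,5-dimethoxybenzoyl chloride | COc1cc(C(=O)Cl)cc(OC)c1 | starting material
17 | (2-bromo-6-hydroxy-4-methoxyphenyl)(3,5-dimethoxyphenyl)methanone | COc1cc(OC)cc(C(=O)c2c(O)cc(OC)cc2Br)c1 | intermediate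
18 | 4-methoxybenzyl chloride | COc1ccc(CCl)cc1 | starting material
19 | {2-bromo-4-methoxy-6-[(4-methoxybenzyl)oxy]phenyl}(3,5-dimethoxyphenyl)methanone | COc1ccc(COc2cc(OC)cc(Br)c2C(=O)c2cc(OC)cc(OC)c2)cc1 | intermediate
20 | [{2-bromo-4-methoxy-6-[(4-methoxybenzyl)oxy]phenyl}(3,5-dimethoxyphenyl)methylidene]hydrazine (E/Z mixture) | COc1ccc(COc2cc(OC)cc(Br)c2C(=NN)c2cc(OC)cc(OC)c2)cc1 | intermediate
21 | 1-bromo-2-[diazo(3,5-dimethoxyphenyl)methyl]-5-methoxy-3-[(4-methoxybenzyl)oxy]benzene | COc1ccc(COc2cc(OC)cc(Br)c2C(=[N+]=[N-])c2cc(OC)cc(OC)c2)cc1 | intermediate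
22 | (2R,3S)-4-bromo-3-(3,5-dimethoxyphenyl)-6-methoxy-2-(4-methoxyphenyl)-2,3-dihydro-1-benzofuran (cis) | Brc1cc(OC)cc2c1[C@H](c1cc(OC)cc(OC)c1)[C@H](c1ccc(OC)cc1)O2 | intermediate
23 | 5-formyl-2-hydroxybenzonitrile | N#Cc1cc(C=O)ccc1O | starting material
24 | 5-formyl-2-[(4-methoxybenzyl)oxy]benzonitrile | COc1ccc(COc2ccc(C=O)cc2C#N)cc1 | intermediate
25 | 5-(1,3-dioxolan-2-yl)-2-[(4-methoxybenzyl)oxy]benzonitrile | COc1ccc(COc2ccc(C3OCCO3)cc2C#N)cc1 | intermediate
26 | [(2R,3S)-3-(3,5-dimethoxyphenyl)-6-methoxy-2-(4-methoxyphenyl)-2,3-dihydro-1-benzofuran-4-yl]lithium | [Li]c1cc(OC)cc2c1[C@H](c1cc(OC)cc(OC)c1)[C@H](c1ccc(OC)cc1)O2 | intermediate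
27 | 1-[(2R,3S)-3-(3,5-dimethoxyphenyl)-6-methoxy-2-(4-methoxyphenyl)-2,3-dihydro-1-benzofuran-4-yl]-1-{5-(1,3-dioxolan-2-yl)-2-[(4-methoxybenzyl)oxy]phenyl}methanimine | N=C(c1cc(OC)cc2c1[C@H](c1cc(OC)cc(OC)c1)[C@H](c1ccc(OC)cc1)O2)c1cc(C2OCCO2)ccc1OCc1ccc(OC)cc1 | intermediate
28 | [{(2R,3S)-3-(3,5-dimethoxyphenyl)-6-methoxy-2-(4-methoxyphenyl)-2,3-dihydro-1-benzofuran-4-yl}{5-(1,3-dioxolan-2-yl)-2-[(4-methoxybenzyl)oxy]phenyl}methylidene]hydrazine (E/Z mixture) | NN=C(c1cc(OC)cc2c1[C@H](c1cc(OC)cc(OC)c1)[C@H](c1ccc(OC)cc1)O2)c1cc(C2OCCO2)ccc1OCc1ccc(OC)cc1 | intermediate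
29 | (2R,3S)-4-[diazo{5-(1,3-dioxolan-2-yl)-2-[(4-methoxybenzyl)oxy]phenyl}methyl]-3-(3,5-dimethoxyphenyl)-6-methoxy-2-(4-methoxyphenyl)-2,3-dihydro-1-benzofuran | [N-]=[N+]=C(c1cc(OC)cc2c1[C@H](c1cc(OC)cc(OC)c1)[C@H](c1ccc(OC)cc1)O2)c1cc(C2OCCO2)ccc1OCc1ccc(OC)cc1 | intermediate
30 | (2S,3R)-3-[(2R,3S)-3-(3,5-dimethoxyphenyl)-6-methoxy-2-(4-methoxyphenyl)-2,3-dihydro-1-benzofuran-4-yl]-5-(1,3-dioxolan-2-yl)-2-(4-methoxyphenyl)-2,3-dihydro-1-benzofuran (both rings cis) | O1CCOC1c1ccc2c(c1)[C@@H](c1cc(OC)cc3c1[C@H](c1cc(OC)cc(OC)c1)[C@H](c1ccc(OC)cc1)O3)[C@@H](c1ccc(OC)cc1)O2 | intermediate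
31 | (2R,3R)-3-[(2S,3S)-3-(3,5-dimethoxyphenyl)-6-methoxy-2-(4-methoxyphenyl)-2,3-dihydro-1-benzofuran-4-yl]-2-(4-methoxyphenyl)-2,3-dihydro-1-benzofuran-5-carbaldehyde (both rings trans) | O=Cc1ccc2c(c1)[C@@H](c1cc(OC)cc3c1[C@H](c1cc(OC)cc(OC)c1)[C@@H](c1ccc(OC)cc1)O3)[C@H](c1ccc(OC)cc1)O2 | intermediate
32 | nona-O-methyl ether of the target: (2R,3R)-3-[(2S,3S)-3-(3,5-dimethoxyphenyl)-6-methoxy-2-(4-methoxyphenyl)-2,3-dihydro-1-benzofuran-4-yl]-5-{(E)-2-[3-(3,5-dimethoxyphenyl)-6-methoxy-2-(4-methoxyphenyl)-1-benzofuran-4-yl]ethenyl}-2-(4-methoxyphenyl)-2,3-dihydro-1-benzofuran | COc1ccc(-c2oc3cc(OC)cc(/C=C/c4ccc5c(c4)[C@@H](c4cc(OC)cc6c4[C@H](c4cc(OC)cc(OC)c4)[C@@H](c4ccc(OC)cc4)O6)[C@H](c4ccc(OC)cc4)O5)c3c2-c2cc(OC)cc(OC)c2)cc1 | intermediate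
33 | CNP0135983.1: 5-[(2S,3S)-4-[(2R,3R)-5-{(E)-2-[3-(3,5-dihydroxyphenyl)-6-hydroxy-2-(4-hydroxyphenyl)-1-benzofuran-4-yl]ethenyl}-2-(4-hydroxyphenyl)-2,3-dihydro-1-benzofuran-3-yl]-6-hydroxy-2-(4-hydroxyphenyl)-2,3-dihydro-1-benzofuran-3-yl]benzene-1,3-diol | Oc1ccc(-c2oc3cc(O)cc(/C=C/c4ccc5c(c4)[C@@H](c4cc(O)cc6c4[C@H](c4cc(O)cc(O)c4)[C@@H](c4ccc(O)cc4)O6)[C@H](c4ccc(O)cc4)O5)c3c2-c2cc(O)cc(O)c2)cc1 | target

## Step count and least certain steps

Total step count: 21. Longest linear sequence: 12 steps (steps 1–10, 20 and 21). The eastern branch (steps 11–14 and 17–19) and its side branch (steps 15–16) join at steps 17 and 20.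

**Step 9 (key step).** The likely failure is that bromide displacement by the phenoxide is too slow in the crowded tetrasubstituted acrylate. Acidification would then only relactonise 11 to 10, or prolonged heating would cost the carboxyl group before the ring has closed. The fallback leaves the contraction and builds the furan ring on the salicylate. It sets out from 5 and returns at 12.
- K2CO3 in MeOH removes the acetate to give methyl 2-[(diphenylphosphoryl)methyl]-6-hydroxy-4-methoxybenzoate F1.
- Methyl bromoacetate and K2CO3 give methyl 2-[(diphenylphosphoryl)methyl]-4-methoxy-6-(2-methoxy-2-oxoethoxy)benzoate F2.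
- Dieckmann condensation with NaOMe gives methyl 4-[(diphenylphosphoryl)methyl]-3-hydroxy-6-methoxy-1-benzofuran-2-carboxylate F3.
- PhNTf2 gives methyl 4-[(diphenylphosphoryl)methyl]-6-methoxy-3-(trifluoromethanesulfonyloxy)-1-benzofuran-2-carboxylate F4.
- Suzuki–Miyaura coupling with 9 gives methyl 3-(3,5-dimethoxyphenyl)-4-[(diphenylphosphoryl)methyl]-6-methoxy-1-benzofuran-2-carboxylate F5.
- Saponification with LiOH gives 12.

**Step 18.** The cis-dihydrofuran next to the carbene may impose a facial bias that opposes Rh2(PTAD)4, giving poor selectivity at C3 of DHB-1. The hindered carbene may also be diverted to azine formation or to insertion into the C2–H bond of DHB-2. The fallback changes the substrate, not the catalyst. It sets out from 22 and returns at 31.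
- CF3CO2H epimerises 22 first to (2S,3S)-4-bromo-3-(3,5-dimethoxyphenyl)-6-methoxy-2-(4-methoxyphenyl)-2,3-dihydro-1-benzofuran F6.
- The operations of step 17 with 25 give the trans-configured hydrazone [{(2S,3S)-3-(3,5-dimethoxyphenyl)-6-methoxy-2-(4-methoxyphenyl)-2,3-dihydro-1-benzofuran-4-yl}{5-(1,3-dioxolan-2-yl)-2-[(4-methoxybenzyl)oxy]phenyl}methylidene]hydrazine F7.
- The insertion is then run on a carbene whose neighbouring 2-aryl group lies on the other face. It gives (2S,3R)-3-[(2S,3S)-3-(3,5-dimethoxyphenyl)-6-methoxy-2-(4-methoxyphenyl)-2,3-dihydro-1-benzofuran-4-yl]-5-(1,3-dioxolan-2-yl)-2-(4-methoxyphenyl)-2,3-dihydro-1-benzofuran F8.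
- F8 needs only DHB-1 inverted under the conditions of step 19 and gives 31.

**Step 14.** The carbene carries an aryl group with two ortho substituents (Br and OCH2Ar) and is forced out of conjugation. Low enantioselectivity or a slow insertion may result, and the hydrazone of step 13 may already form sluggishly. The fallback gives up asymmetric catalysis for this ring. It sets out from 19 and returns at 31.
- KOt-Bu in DMF (carbanion cyclisation onto the ketone and dehydration) gives 4-bromo-3-(3,5-dimethoxyphenyl)-6-methoxy-2-(4-methoxyphenyl)-1-benzofuran F9.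
- Ionic hydrogenation with Et3SiH in CF3CO2H gives racemic trans-4-bromo-3-(3,5-dimethoxyphenyl)-6-methoxy-2-(4-methoxyphenyl)-2,3-dihydro-1-benzofuran F10.
- Chromatography on a chiral stationary phase gives the (2S,3S)-bromide F6.
- F6 is carried through F7 and F8 as described for step 18 and gives 31.

**Step 19.** Ionisation of the C2–O bond of DHB-1 gives a cation within reach of the 3,5-dimethoxyphenyl ring on C3 of DHB-2. Irreversible Friedel–Crafts capture to a seven-membered ring may compete with reclosure, or the inversion may stop short of completion. The fallback moves the inversion to the end of the synthesis. It sets out from 30 and returns at 33.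
- PPTS in aqueous acetone removes only the acetal and gives (2S,3R)-3-[(2R,3S)-3-(3,5-dimethoxyphenyl)-6-methoxy-2-(4-methoxyphenyl)-2,3-dihydro-1-benzofuran-4-yl]-2-(4-methoxyphenyl)-2,3-dihydro-1-benzofuran-5-carbaldehyde F11.
- Horner–Wittig olefination with 14 gives the nona-O-methyl ether with both dihydrofurans cis F12.
- BBr3 cleaves the ethers and inverts C2 in both rings in one operation. By then the neighbouring arenes are O-borylated and much poorer nucleophiles. The product is 33.

**Step 5.** The CH2P(O)Ph2 group ortho to the ester is acidic. Its deprotonation may lower the electrophilicity of the ester, and acetyl transfer may compete, so the Claisen closure may stall. The fallback runs the Claisen before phosphorus is introduced. It sets out from 3 and returns at 7.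
- LiN(SiMe3)2 gives 4-hydroxy-7-methoxy-5-methyl-2H-chromen-2-one F13.
- NBS gives 3-bromo-4-hydroxy-7-methoxy-5-methyl-2H-chromen-2-one F14.
- O-methylation with Me3SiCHN2 gives 3-bromo-4,7-dimethoxy-5-methyl-2H-chromen-2-one F15.
- Wohl–Ziegler bromination gives 3-bromo-5-(bromomethyl)-4,7-dimethoxy-2H-chromen-2-one F16.
- Arbuzov reaction with Ph2POEt gives 3-bromo-5-[(diphenylphosphoryl)methyl]-4,7-dimethoxy-2H-chromen-2-one F17.
- LiCl in hot DMF cleaves the vinylogous methyl ester and gives 7.

**Step 21.** Nine ether cleavages require a large excess of BBr3 for a long time on the one molecule that holds the stilbene, the benzofuran and both dihydrofurans. Opening of a C2–O bond with cation capture, or acid-induced cyclisation at the stilbene, may erode the material. The fallback divides the deprotection between the halves and ends with fluoride. It sets out from 14 and 31 and returns at 33.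
- BBr3 on 14 gives the tetraphenol {[3-(3,5-dihydroxyphenyl)-6-hydroxy-2-(4-hydroxyphenyl)-1-benzofuran-4-yl]methyl}(diphenyl)phosphine oxide F18.
- t-BuMe2SiCl and imidazole give its tetrakis(tert-butyldimethylsilyl) ether F19.
- BBr3 at low temperature on 31, where no stilbene is present and the rings can be checked before the union, gives the pentaphenol (2R,3R)-3-[(2S,3S)-3-(3,5-dihydroxyphenyl)-6-hydroxy-2-(4-hydroxyphenyl)-2,3-dihydro-1-benzofuran-4-yl]-2-(4-hydroxyphenyl)-2,3-dihydro-1-benzofuran-5-carbaldehyde F20.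
- Silylation gives its pentakis(tert-butyldimethylsilyl) ether F21.
- Horner–Wittig olefination of F19 with F21 using KN(SiMe3)2 gives the nonakis(tert-butyldimethylsilyl) ether of the target F22.
- n-Bu4NF buffered with AcOH gives 33.

## Further compounds

F1 | step 9 | methyl 2-[(diphenylphosphoryl)methyl]-6-hydroxy-4-methoxybenzoate | COC(=O)c1c(O)cc(OC)cc1CP(=O)(c1ccccc1)c1ccccc1
F2 | step 9 | methyl 2-[(diphenylphosphoryl)methyl]-4-methoxy-6-(2-methoxy-2-oxoethoxy)benzoate | COC(=O)COc1cc(OC)cc(CP(=O)(c2ccccc2)c2ccccc2)c1C(=O)OC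
F3 | step 9 | methyl 4-[(diphenylphosphoryl)methyl]-3-hydroxy-6-methoxy-1-benzofuran-2-carboxylate | COC(=O)c1oc2cc(OC)cc(CP(=O)(c3ccccc3)c3ccccc3)c2c1O
F4 | step 9 | methyl 4-[(diphenylphosphoryl)methyl]-6-methoxy-3-(trifluoromethanesulfonyloxy)-1-benzofuran-2-carboxylate | COC(=O)c1oc2cc(OC)cc(CP(=O)(c3ccccc3)c3ccccc3)c2c1OS(=O)(=O)C(F)(F)F
F5 | step 9 | methyl 3-(3,5-dimethoxyphenyl)-4-[(diphenylphosphoryl)methyl]-6-methoxy-1-benzofuran-2-carboxylate | COC(=O)c1oc2cc(OC)cc(CP(=O)(c3ccccc3)c3ccccc3)c2c1-c1cc(OC)cc(OC)c1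
F6 | step 18 | (2S,3S)-4-bromo-3-(3,5-dimethoxyphenyl)-6-methoxy-2-(4-methoxyphenyl)-2,3-dihydro-1-benzofuran (trans) | Brc1cc(OC)cc2c1[C@H](c1cc(OC)cc(OC)c1)[C@@H](c1ccc(OC)cc1)O2
F7 | step 18 | [{(2S,3S)-3-(3,5-dimethoxyphenyl)-6-methoxy-2-(4-methoxyphenyl)-2,3-dihydro-1-benzofuran-4-yl}{5-(1,3-dioxolan-2-yl)-2-[(4-methoxybenzyl)oxy]phenyl}methylidene]hydrazine | NN=C(c1cc(OC)cc2c1[C@H](c1cc(OC)cc(OC)c1)[C@@H](c1ccc(OC)cc1)O2)c1cc(C2OCCO2)ccc1OCc1ccc(OC)cc1
F8 | step 18 | (2S,3R)-3-[(2S,3S)-3-(3,5-dimethoxyphenyl)-6-methoxy-2-(4-methoxyphenyl)-2,3-dihydro-1-benzofuran-4-yl]-5-(1,3-dioxolan-2-yl)-2-(4-methoxyphenyl)-2,3-dihydro-1-benzofuran | O1CCOC1c1ccc2c(c1)[C@@H](c1cc(OC)cc3c1[C@H](c1cc(OC)cc(OC)c1)[C@@H](c1ccc(OC)cc1)O3)[C@@H](c1ccc(OC)cc1)O2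
F9 | step 14 | 4-bromo-3-(3,5-dimethoxyphenyl)-6-methoxy-2-(4-methoxyphenyl)-1-benzofuran | COc1ccc(-c2oc3cc(OC)cc(Br)c3c2-c2cc(OC)cc(OC)c2)cc1
F10 | step 14 | racemic trans-4-bromo-3-(3,5-dimethoxyphenyl)-6-methoxy-2-(4-methoxyphenyl)-2,3-dihydro-1-benzofuran | Brc1cc(OC)cc2c1[C@H](c1cc(OC)cc(OC)c1)[C@@H](c1ccc(OC)cc1)O2.Brc1cc(OC)cc2c1[C@@H](c1cc(OC)cc(OC)c1)[C@H](c1ccc(OC)cc1)O2
F11 | step 19 | (2S,3R)-3-[(2R,3S)-3-(3,5-dimethoxyphenyl)-6-methoxy-2-(4-methoxyphenyl)-2,3-dihydro-1-benzofuran-4-yl]-2-(4-methoxyphenyl)-2,3-dihydro-1-benzofuran-5-carbaldehyde (both rings cis) | O=Cc1ccc2c(c1)[C@@H](c1cc(OC)cc3c1[C@H](c1cc(OC)cc(OC)c1)[C@H](c1ccc(OC)cc1)O3)[C@@H](c1ccc(OC)cc1)O2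
F12 | step 19 | nona-O-methyl ether with both dihydrofurans cis: (2S,3R)-3-[(2R,3S)-3-(3,5-dimethoxyphenyl)-6-methoxy-2-(4-methoxyphenyl)-2,3-dihydro-1-benzofuran-4-yl]-5-{(E)-2-[3-(3,5-dimethoxyphenyl)-6-methoxy-2-(4-methoxyphenyl)-1-benzofuran-4-yl]ethenyl}-2-(4-methoxyphenyl)-2,3-dihydro-1-benzofuran | COc1ccc(-c2oc3cc(OC)cc(/C=C/c4ccc5c(c4)[C@@H](c4cc(OC)cc6c4[C@H](c4cc(OC)cc(OC)c4)[C@H](c4ccc(OC)cc4)O6)[C@@H](c4ccc(OC)cc4)O5)c3c2-c2cc(OC)cc(OC)c2)cc1
F13 | step 5 | 4-hydroxy-7-methoxy-5-methyl-2H-chromen-2-one | O=c1cc(O)c2c(C)cc(OC)cc2o1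
F14 | step 5 | 3-bromo-4-hydroxy-7-methoxy-5-methyl-2H-chromen-2-one | O=c1c(Br)c(O)c2c(C)cc(OC)cc2o1
F15 | step 5 | 3-bromo-4,7-dimethoxy-5-methyl-2H-chromen-2-one | O=c1c(Br)c(OC)c2c(C)cc(OC)cc2o1
F16 | step 5 | 3-bromo-5-(bromomethyl)-4,7-dimethoxy-2H-chromen-2-one | O=c1c(Br)c(OC)c2c(CBr)cc(OC)cc2o1
F17 | step 5 | 3-bromo-5-[(diphenylphosphoryl)methyl]-4,7-dimethoxy-2H-chromen-2-one | O=c1c(Br)c(OC)c2c(CP(=O)(c3ccccc3)c3ccccc3)cc(OC)cc2o1
F18 | step 21 | {[3-(3,5-dihydroxyphenyl)-6-hydroxy-2-(4-hydroxyphenyl)-1-benzofuran-4-yl]methyl}(diphenyl)phosphine oxide | Oc1ccc(-c2oc3cc(O)cc(CP(=O)(c4ccccc4)c4ccccc4)c3c2-c2cc(O)cc(O)c2)cc1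
F19 | step 21 | tetrakis(tert-butyldimethylsilyl) ether of F18 | CC(C)(C)[Si](C)(C)Oc1ccc(-c2oc3cc(O[Si](C)(C)C(C)(C)C)cc(CP(=O)(c4ccccc4)c4ccccc4)c3c2-c2cc(O[Si](C)(C)C(C)(C)C)cc(O[Si](C)(C)C(C)(C)C)c2)cc1
F20 | step 21 | (2R,3R)-3-[(2S,3S)-3-(3,5-dihydroxyphenyl)-6-hydroxy-2-(4-hydroxyphenyl)-2,3-dihydro-1-benzofuran-4-yl]-2-(4-hydroxyphenyl)-2,3-dihydro-1-benzofuran-5-carbaldehyde | O=Cc1ccc2c(c1)[C@@H](c1cc(O)cc3c1[C@H](c1cc(O)cc(O)c1)[C@@H](c1ccc(O)cc1)O3)[C@H](c1ccc(O)cc1)O2
F21 | step 21 | pentakis(tert-butyldimethylsilyl) ether of F20 | O=Cc1ccc2c(c1)[C@@H](c1cc(O[Si](C)(C)C(C)(C)C)cc3c1[C@H](c1cc(O[Si](C)(C)C(C)(C)C)cc(O[Si](C)(C)C(C)(C)C)c1)[C@@H](c1ccc(O[Si](C)(C)C(C)(C)C)cc1)O3)[C@H](c1ccc(O[Si](C)(C)C(C)(C)C)cc1)O2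
F22 | step 21 | nonakis(tert-butyldimethylsilyl) ether of the target | CC(C)(C)[Si](C)(C)Oc1ccc(-c2oc3cc(O[Si](C)(C)C(C)(C)C)cc(/C=C/c4ccc5c(c4)[C@@H](c4cc(O[Si](C)(C)C(C)(C)C)cc6c4[C@H](c4cc(O[Si](C)(C)C(C)(C)C)cc(O[Si](C)(C)C(C)(C)C)c4)[C@@H](c4ccc(O[Si](C)(C)C(C)(C)C)cc4)O6)[C@H](c4ccc(O[Si](C)(C)C(C)(C)C)cc4)O5)c3c2-c2cc(O[Si](C)(C)C(C)(C)C)cc(O[Si](C)(C)C(C)(C)C)c2)cc1
A1 | alternative 1 | methyl 3-(3,5-dimethoxyphenyl)-6-hydroxy-2-(4-methoxyphenyl)-1-benzofuran-4-carboxylate | COC(=O)c1cc(O)cc2oc(-c3ccc(OC)cc3)c(-c3cc(OC)cc(OC)c3)c12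
A2 | alternative 1 | methyl 2-[2-(2-diazoacetyl)-4-(3,5-dimethoxyphenyl)-5-(4-methoxyphenyl)furan-3-yl]prop-2-enoate | COC(=O)C(=C)c1c(C(=O)C=[N+]=[N-])oc(-c2ccc(OC)cc2)c1-c1cc(OC)cc(OC)c1
A3 | alternative 2 | (2S,3R)-5-bromo-3-[(2S,3S)-3-(3,5-dimethoxyphenyl)-6-methoxy-2-(4-methoxyphenyl)-2,3-dihydro-1-benzofuran-4-yl]-2-(4-methoxyphenyl)-2,3-dihydro-1-benzofuran | Brc1ccc2c(c1)[C@@H](c1cc(OC)cc3c1[C@H](c1cc(OC)cc(OC)c1)[C@@H](c1ccc(OC)cc1)O3)[C@@H](c1ccc(OC)cc1)O2
A4 | alternative 2 | (2S,3S)-4-[{5-bromo-2-[(4-methoxybenzyl)oxy]phenyl}(diazo)methyl]-3-(3,5-dimethoxyphenyl)-6-methoxy-2-(4-methoxyphenyl)-2,3-dihydro-1-benzofuran | [N-]=[N+]=C(c1cc(Br)ccc1OCc1ccc(OC)cc1)c1cc(OC)cc2c1[C@H](c1cc(OC)cc(OC)c1)[C@@H](c1ccc(OC)cc1)O2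
A5 | alternative 3 | methyl 3-(3,5-dimethoxyphenyl)-6-methoxy-2-(4-methoxyphenyl)-1-benzofuran-4-carboxylate | COC(=O)c1cc(OC)cc2oc(-c3ccc(OC)cc3)c(-c3cc(OC)cc(OC)c3)c12
A6 | alternative 3 | methyl 3-[2-(3,5-dimethoxyphenyl)-1-(4-methoxyphenyl)-2-oxoethoxy]-5-methoxybenzoate | COC(=O)c1cc(OC)cc(OC(C(=O)c2cc(OC)cc(OC)c2)c2ccc(OC)cc2)c1
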